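**Assumption:** the target SMILES has no stereocentres, and the macrocycle's conformers interconvert. The compound is therefore achiral and no stereocontrol is needed.

## Retrosynthetic overview
1. The only ring formed by bond construction is the 15-membered macrocycle. It is closed last by acyl-radical addition (from an acyl selenide) to a styrene. This forms the C2–C3 bond and the ketone together, and the benzylic radical it leaves behind is reduced.
2. Both arenes therefore arrive intact as a diaryl ether. Its C–O bond is made by a chemoselective Cu-catalysed Ullmann coupling of a 2-methoxyresorcinol acid with 4-bromo-2-iodoanisole. The Br is then converted to vinyl by Suzuki coupling.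
3. The 2-methoxyresorcinol acid is built from resorcinol: bis-MOM protection, C2 oxygenation and methylation, ortho-lithiation/glutaric anhydride acylation, then Clemmensen reduction.

## Forward route

**Step 1**
Reactants: 1 resorcinol (benzene-1,3-diol)
Product: 2 1,3-bis(methoxymethoxy)benzene
Conditions: NaH, MOMCl, THF/DMF, 0 °C → rt
Reagents that add atoms: chloromethyl methyl ether, COCCl
Why: double Williamson-type O-alkylation installs the ortho-directing MOM groups and blocks both phenols.

**Step 2**
Reactants: 2
Product: 3 2,6-bis(methoxymethoxy)phenol
Conditions: n-BuLi, Et2O, 0 °C; B(OMe)3, –78 °C → rt; then H2O2, aq. NaOH, 0 °C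
Reagents that add atoms: trimethyl borate, COB(OC)OC (boron carrier, lost on work-up); hydrogen peroxide, OO (supplies the phenolic O)
Why: directed ortho-metalation occurs at C2, the site between the two OMOM groups. Borylation followed by oxidative B→O conversion installs the central oxygen.

**Step 3**
Reactants: 3
Product: 4 2-methoxy-1,3-bis(methoxymethoxy)benzene
Conditions: MeI, K2CO3, acetone, reflux
Reagents that add atoms: methyl iodide, CI
Why: O-methylation of the only free phenol sets the central OMe (the b6 OMe of the target).

**Step 4**
Reactants: 4; 5 glutaric anhydride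
Product: 6 5-[3-methoxy-2,4-bis(methoxymethoxy)phenyl]-5-oxopentanoic acid
Conditions: n-BuLi, TMEDA, THF, –78 → –20 °C; the aryllithium is then transferred (inverse addition) into 5 (2 equiv) in THF at –78 °C; aq. NaH2PO4 work-up
Reagents that add atoms: none
Why: MOM-directed lithiation at C4/C6, which are equivalent, puts the acyl group ortho to one OMOM and para to the other, which is the ring-B pattern. Inverse addition to the cyclic anhydride limits over-addition (organolithium + anhydride → keto acid).

**Step 5**
Reactants: 6
Product: 7 5-(2,4-dihydroxy-3-methoxyphenyl)pentanoic acid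
Conditions: Zn(Hg), conc. HCl, toluene, 100 °C
Reagents that add atoms: none
Why: Clemmensen reduction converts the aryl ketone to CH2, as in the classical acylresorcinol → alkylresorcinol conversion, and the hot HCl cleaves both MOM acetals in the same pot. The acid, OMe and free phenols survive.

**Step 6**
Reactants: 8 anisole
Product: 9 4-bromoanisole
Conditions: NBS, MeCN, rt
Reagents that add atoms: N-bromosuccinimide, O=C1CCC(=O)N1Br
Why: electrophilic aromatic bromination goes para to OMe.

**Step 7**
Reactants: 9
Product: 10 4-bromo-2-iodoanisole
Conditions: NIS, cat. TsOH, MeCN, 50 °C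
Reagents that add atoms: N-iodosuccinimide, O=C1CCC(=O)N1I
Why: with the para position blocked, iodination occurs ortho to OMe. This gives a dihalide with differentiated C–I and C–Br bonds.

**Step 8**
Reactants: 7; 10
Product: 11 5-[4-(5-bromo-2-methoxyphenoxy)-3-methoxy-2-hydroxyphenyl]pentanoic acid
Conditions: CuI (10 mol%), picolinic acid (20 mol%), K3PO4 (3.5 equiv), DMSO, 90 °C
Reagents that add atoms: none (both partners are the reactants)
Why: Ullmann-type C–O coupling is selective for C–I over C–Br. The less hindered C4-OH (b1) couples in preference to the C2-OH (b5), which is flanked by the chain and the OMe, and the carboxylate is not a competent nucleophile.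

**Step 9**
Reactants: 11
Product: 12 5-[4-(2-methoxy-5-vinylphenoxy)-3-methoxy-2-hydroxyphenyl]pentanoic acid
Conditions: K vinyltrifluoroborate, PdCl2(dppf) (10 mol%), Et3N, i-PrOH/H2O, 80 °C
Reagents that add atoms: potassium vinyltrifluoroborate, C=C[B-](F)(F)F.[K+]
Why: Suzuki–Miyaura vinylation installs the radical acceptor and tolerates free phenol and acid.

**Step 10**
Reactants: 12
Product: 13 Se-phenyl 5-[4-(2-methoxy-5-vinylphenoxy)-3-methoxy-2-hydroxyphenyl]pentaneselenoate
Conditions: (PhSe)2, PBu3, THF, rt
Reagents that add atoms: diphenyl diselenide, c1ccc(cc1)[Se][Se]c1ccccc1; tributylphosphine, CCCCP(CCCC)CCCC (O is lost as Bu3P=O; PhSe is retained)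
Why: Grieco-type dehydrative acyl selenide formation gives a stable, chemoselective acyl-radical precursor.

**Step 11**
Reactants: 13
Product: 14 juglanin A
Conditions: Bu3SnH (0.03 M, syringe pump over 8 h), AIBN (cat.), benzene, 80 °C, substrate 1–2 mM
Reagents that add atoms: none (Bu3SnH supplies H only; PhSe leaves as Bu3SnSePh)
Why: Proposed new method: Bu3Sn• abstracts PhSe to give the primary acyl radical. This adds 15-endo to the terminal CH2 of the styrene, forming the C2–C3 bond and the ketone together and leaving a stabilised benzylic radical, which is quenched by Bu3SnH. The rigid meta- and para-phenylene units pre-organise the two ends, and slow addition at high dilution suppresses aldehyde formation, decarbonylation and oligomerisation. The closest known reaction type is acyl-selenide acyl-radical cyclisation onto alkenes. No stereocentre is created because C1 becomes CH2.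

## Compound list
1 | resorcinol | Oc1cccc(O)c1 | starting material
2 | 1,3-bis(methoxymethoxy)benzene | COCOc1cccc(OCOC)c1 | intermediate
3 | 2,6-bis(methoxymethoxy)phenol | COCOc1cccc(OCOC)c1O | intermediate
4 | 2-methoxy-1,3-bis(methoxymethoxy)benzene | COCOc1cccc(OCOC)c1OC | intermediate
5 | glutaric anhydride | O=C1CCCC(=O)O1 | starting material
6 | 5-[3-methoxy-2,4-bis(methoxymethoxy)phenyl]-5-oxopentanoic acid | COCOc1ccc(C(=O)CCCC(=O)O)c(OCOC)c1OC | intermediate
7 | 5-(2,4-dihydroxy-3-methoxyphenyl)pentanoic acid | OC(=O)CCCCc1ccc(O)c(OC)c1O | intermediate
8 | anisole | COc1ccccc1 | starting material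
9 | 4-bromoanisole | COc1ccc(Br)cc1 | intermediate
10 | 4-bromo-2-iodoanisole | COc1ccc(Br)cc1I | intermediate
11 | 5-[4-(5-bromo-2-methoxyphenoxy)-3-methoxy-2-hydroxyphenyl]pentanoic acid | OC(=O)CCCCc1ccc(Oc2cc(Br)ccc2OC)c(OC)c1O | intermediate
12 | 5-[4-(2-methoxy-5-vinylphenoxy)-3-methoxy-2-hydroxyphenyl]pentanoic acid | OC(=O)CCCCc1ccc(Oc2cc(C=C)ccc2OC)c(OC)c1O | intermediate
13 | Se-phenyl selenoester of 12 | O=C(CCCCc1ccc(Oc2cc(C=C)ccc2OC)c(OC)c1O)[Se]c1ccccc1 | intermediate
14 | juglanin A (no stereocentres) | COc1ccc2cc1Oc1ccc(c(O)c1OC)CCCCC(=O)CC2 | target

## Totals
- Total steps: 11.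
- Longest linear sequence: 9 (steps 1–5, 8–11).
- Three steps most likely to fail:
  1. **Step 11, radical macrocyclisation.** Premature reduction or decarbonylation of the acyl radical, or oligomerisation, may dominate. Fallback: change the ring-closing method to macro-ring-closing metathesis. Convert acid 7 to the Weinreb amide and add vinylMgBr to give the vinyl ketone, then close styrene + vinyl ketone with a Grubbs-type catalyst to the enone macrocycle, and hydrogenate to 14.
  2. **Step 8, Ullmann coupling on the free dihydroxy acid.** Hindrance or poor regioselectivity between the two phenols may be a problem. Fallback: make the 2,4-dihydroxyaryl ketone first by glutaric anhydride/BF3 acylation of 2-methoxyresorcinol (from deprotecting 4). There the 2-OH is H-bond-locked and the 4-OH is acidic, so arylation with 10 is chelation-controlled. Clemmensen reduction then follows.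
  3. **Step 4, lithiation/anhydride acylation.** Over-addition to the ketone or low yield are the risks. Fallback: drop the organolithium route. Deprotect 4 to 2-methoxyresorcinol and acylate it directly with glutaric anhydride/BF3·OEt2 (resorcinol-type Friedel–Crafts), then continue with the Clemmensen step.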